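The data were generated by integration from invented constants, and the scatter is random.

Count the second substrate.

the same everywhere: starting material 0.020 M; free enzyme 10 µM

| charge | second substrate | protic impurity | remark |
|---|---|---|---|
| noon | 0.0095 M | 0.020 M | run made earlier |
| dawn | 0.038 M | 0.020 M | run made earlier |
| flask | 0.0190 M | 0.0200 M |  |

- noon (time / min: target / %, starting material / %): 1.00: 7.0, 95.7; 2.00: 9.0, 89.5; 3.00: 12.9, 86.6; 5.00: 11.9, 87.3; 8.00: 11.9, 87.0; 15.0: 12.2, 88.1
- dawn (time / min: target / %, starting material / %): 1.00: 8.9, 89.9; 3.00: 28.4, 70.2; 5.00: 42.9, 55.5; 8.00: 61.0, 39.1; 12.0: 75.2, 25.9; 15.0: 83.6, 15.0

(each reading ± 1 percentage point)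

* apparent order in second substrate when 10 % of the starting material are converted (percent change of the rate of making target for one percent more second substrate charged)
* apparent order in free enzyme when 10 % of the starting material are converted (percent change of the rate of making target for one percent more free enzyme charged)
* factor on the rate of making target when 10 % of the starting material are converted if free enzyme is charged twice over

Read the last rows of the two tables against each other. The noon run stands at 12.2 % of target with 88.1 % of the starting material unused, while the dawn run, with 4.00 times the c of second substrate, is still climbing. Now read noon's target in moles against its charge of second substrate: this gives the yield on second substrate, the target made per second substrate charged, 0.257. I read the rest as lost to the protic impurity, so noon loses 2.89 of second substrate for each target made.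

The flask, like noon, has a c of second substrate below that of protic impurity, so I carry noon's yield over. My reckoning is that the flask stalls near 24.4 % of target. With loss ahead of target, more free enzyme should reach 10 % conversion sooner, with more second substrate unquenched. So I expect an order in free enzyme above one and a doubling factor above 2, though that part is a guess, since no earlier run changes the enzyme charge.

The forecast differs on the enzyme, giving an order in free enzyme of 1 (0.6 to 1.2) and a doubling factor of 2 (1.5 to 2.3) with “I assume it is first order”, and an order of 0.8 (0.4 to 1.3) in second substrate.

The flask gives 0.66 in second substrate, 1.3 in free enzyme and a doubling factor of 2.31.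

    starting material + free enzyme ⇌ first complex (K = 57.0 L mol⁻¹, k = 74000 L mol⁻¹ s⁻¹)
    first complex → loaded enzyme + first product (k = 11.0 s⁻¹)
    second substrate + loaded enzyme ⇌ second complex (K = 33.0 L mol⁻¹, k = 88000 L mol⁻¹ s⁻¹)
    second complex → free enzyme + target (k = 26.0 s⁻¹)
    second substrate + protic impurity → quenched reagent (k = 0.770 L mol⁻¹ s⁻¹)
    free enzyme ⇌ dormant form (K = 0.400, k = 0.0210 s⁻¹)

After 12.0 min the flask holds 26.5 % of target, and its limiting reagent, second substrate, is down to 0.0112 % of its charge. The flask's yield on second substrate is then 0.279, beside the 0.257 read from noon. The dawn run, whose c of second substrate exceeds that of protic impurity, already shows 0.440 at its last reading. In the flask, second complex falls back to second substrate and loaded enzyme, the largest single effect on the order in free enzyme. Without that reverse step, the flask's order in free enzyme goes from 1.3 to 1.0.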